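**Retrosynthetic overview**
- GA50 ⇐ (acetal hydrolysis, ester demethylation) 12β-alcohol ⇐ [key step] 1,6-enyne C17≡C16–C15–C8–C14–C13=C12 on an intact ring A/B/C-lactone core. Ring D (C8, C14, C13, C16, C15) is closed last, through C13–C16, by a hydridopalladium borylative carbocyclization followed by C–B oxidation.
- Enabling feature: in ring D the bridgehead C13–H lies between the methylene-bearing C16 and the carbinol C12, and C16 and the C12 oxygen are cis (both β). This is the imprint of a syn carbometalation of a C12=C13 olefin by a C16 vinyl-metal tethered through C15 to C8.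
- Enyne ⇐ ring C 13-ketone (enol triflate, reduction) ⇐ keto acid (decarboxylative alkynylation rebuilds C16–C17) ⇐ C13–C16 cleavage of the 13-hydroxy-16-ketone made from the 16-ene of gibberellic acid. The cut turns the bridgehead oxygen into an ordinary ketone, which is then erased.
- Ring A: Δ1-3β-ol → SN2′ chloride → Δ2-olefin → β-face osmylation → 2β,3β-diol, carried as the acetonide.
- Ring order: A, B, C and the 19,10-lactone come intact from commercial gibberellic acid (GA3, fermentation product); ring D is opened in step 7 and is the last ring closed, in step 12.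

Key step: step 12

Remark: the SMILES is read as 2β,3β,12β-trihydroxy with H-13 (hydroxyl on C12, cis to C16), gibberellane numbering is used throughout, and GA3 is taken as the commercially available, enantiopure starting material.

**Step 1**
Reactants: 1 gibberellic acid (GA3)
Product: 2 GA3 methyl ester
Conditions: Me3SiCHN2, MeOH/PhMe 1:3, 0 °C → rt
Reagents that add atoms: (trimethylsilyl)diazomethane, C[Si](C)(C)C=[N+]=[N-]
Why: Diazoalkane esterification of the only carboxylic acid under neutral conditions, so the base-labile allylic 19,10-lactone does not migrate and no stereocentre is touched.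

**Step 2**
Reactants: 2 GA3 methyl ester
Product: 3 17-nor-16-oxo-GA3 methyl ester (13-hydroxy-16-ketone)
Conditions: O3, CH2Cl2/pyridine, −78 °C, Sudan III end point; then Me2S, −78 °C → rt
Reagents that add atoms: ozone, [O-][O+]=O
Why: Chemoselective ozonolysis (Criegee mechanism) of the electron-rich 1,1-disubstituted C16=C17 olefin, while the ring A C1=C2 olefin, deactivated by two allylic C–O bonds (C3–OH and the C10 lactone oxygen), should survive under indicator control.

**Step 3**
Reactants: 3 17-nor-16-oxo-GA3 methyl ester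
Product: 4 1β-chloro-17-nor-16-oxo-GA5 methyl ester (1β-chloro-2-ene)
Conditions: PPh3, CCl4/MeCN, 60 °C
Reagents that add atoms: carbon tetrachloride, ClC(Cl)(Cl)Cl
Why: Appel-type activation of the allylic 3β-hydroxyl as an alkoxyphosphonium ion and syn SN2′ delivery of chloride to C1 (1β, the outcome expected for this allylic alcohol) moves the olefin to C2=C3; the tertiary bridgehead 13-OH cannot be substituted and the hindered C16 ketone is left alone.

**Step 4**
Reactants: 4 1β-chloro-17-nor-16-oxo-GA5 methyl ester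
Product: 5 17-nor-16-oxo-GA5 methyl ester (Δ2-olefin)
Conditions: Bu3SnH, AIBN (cat.), PhH, 80 °C
Reagents that add atoms: none
Why: Radical chain dehalogenation in which the C1–C2–C3 allyl radical takes hydrogen at C1, the regiochemistry expected for 1-halo-2-enes of this lactone series, leaving C2=C3 in place and erasing the C1 stereocentre.

**Step 5**
Reactants: 5 17-nor-16-oxo-GA5 methyl ester
Product: 6 17-nor-16-oxo-GA8 methyl ester (2β,3β,13-triol)
Conditions: OsO4 (5 mol %), NMO, acetone/H2O 4:1, rt
Reagents that add atoms: N-methylmorpholine N-oxide, C[N+]1([O-])CCOCC1; water, O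
Why: Catalytic osmium tetroxide syn-dihydroxylation of the only remaining olefin, expected from the β face because the α face of ring A is roofed by the diaxial 19,10-lactone bridge, which sets C2 and C3 together as the 2β,3β-cis-diol.

**Step 6**
Reactants: 6 17-nor-16-oxo-GA8 methyl ester
Product: 7 2β,3β-O-isopropylidene-17-nor-16-oxo-GA8 methyl ester
Conditions: Me2C(OMe)2, PPTS (cat.), acetone, rt
Reagents that add atoms: 2,2-dimethoxypropane, COC(C)(C)OC
Why: Acid-catalysed transketalization closes the dioxolane on the cis-diol only (the tertiary 13-OH has no partner), masking the diol against periodate and O3 against later retro-aldol epimerisation.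

**Step 7**
Reactants: 7 2β,3β-O-isopropylidene-17-nor-16-oxo-GA8 methyl ester
Product: 8 13,16-seco keto acid (ring C 13-ketone; C8 carries β-CH2CO2H = C15–C16)
Conditions: NaIO4, THF/H2O 2:1, rt
Reagents that add atoms: water, O
Why: Malaprade-type periodate cleavage of the α-ketol (cyclic periodate ester of the C16 hydrate and the 13-OH) breaks C13–C16, opening ring D to a ring C ketone and a C16 acid without touching any stereocentre.

**Step 8**
Reactants: 8 13,16-seco keto acid
Product: 10 silyl-alkynyl 13-ketone (C8–CH2–C≡C–SiMe3), via N-acyloxyphthalimide ester 9 (not isolated)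
Conditions: N-hydroxyphthalimide, DIC, DMAP (cat.), CH2Cl2, rt; then NiCl2·6H2O (20 mol %), 4,4′-di-tert-butyl-2,2′-bipyridine (20 mol %), Me3SiC≡CZnCl·LiCl, THF/DMF, rt
Reagents that add atoms: (trimethylsilyl)ethynylzinc chloride, C[Si](C)(C)C#C[Zn]Cl; N-hydroxyphthalimide, O=C1c2ccccc2C(=O)N1O (its atoms stay only in 9)
Why: Steglich-type formation of the redox-active ester and nickel-catalysed decarboxylative alkynylation (single-electron reduction, loss of CO2, capture of the primary C15 radical by alkynylnickel) replace the old C16 by the C16≡C17 unit; the acid is the only one in the molecule, the mild zinc acetylide should not add to the ketone, and no stereocentre is formed.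

**Step 9**
Reactants: 10 silyl-alkynyl 13-ketone
Product: 11 Δ12-en-13-yl triflate
Conditions: KN(SiMe3)2, THF, −78 °C; then PhNTf2, −78 → 0 °C
Reagents that add atoms: N-phenylbis(trifluoromethanesulfonimide), O=S(=O)(N(c1ccccc1)S(=O)(=O)C(F)(F)F)C(F)(F)F
Why: Kinetic enolization should occur at C12 and not at the neopentyl C14 (next to quaternary C8), and O-sulfonylation fixes the C12=C13 regiochemistry as the enol triflate; the silyl cap removes the acidic alkyne hydrogen.

**Step 10**
Reactants: 11 Δ12-en-13-yl triflate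
Product: 12 Δ12-olefin with silyl-protected propargyl group
Conditions: Pd(OAc)2 (5 mol %), PPh3 (10 mol %), HCO2H, n-Bu3N, DMF, 60 °C
Reagents that add atoms: none
Why: Palladium-catalysed formate reduction of the enol triflate (oxidative addition to zerovalent palladium, formate-to-hydride exchange with loss of CO2, reductive elimination) gives the C12=C13 olefin regiospecifically; insertion of the C13 vinylpalladium into the tethered alkyne is blocked because it would create a bridgehead olefin.

**Step 11**
Reactants: 12 Δ12-olefin with silyl-protected propargyl group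
Product: 13 1,6-enyne (C17≡C16–C15–C8–C14–C13=C12)
Conditions: K2CO3, MeOH, rt
Reagents that add atoms: none
Why: Methanolysis of the C(sp)–Si bond frees the terminal alkyne; the hindered C7 ester, the lactone and the acetonide are inert to these conditions.

**Step 12**
Reactants: 13 1,6-enyne
Product: 15 GA50 methyl ester 2β,3β-acetonide (12β-alcohol), via C12 pinacol boronate 14 (not isolated)
Conditions: Pd(OAc)2 (10 mol %), B2pin2 (1.5 equiv), MeOH (2 equiv), PhMe, 50 °C; then NaBO3·4H2O, THF/H2O, rt
Reagents that add atoms: bis(pinacolato)diboron, CC1(C)OB(OC1(C)C)B1OC(C)(C)C(C)(C)O1 (boron of 14); sodium perborate, [Na+].[O-]OB=O (the C12 oxygen of 15)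
Why: Proposed new method: a hydridopalladium species formed from Pd(OAc)2, B2pin2 and MeOH should add across the terminal alkyne (Pd on C16, H on C17); the C16 vinylpalladium then inserts the C12=C13 olefin (5-exo-trig closure of ring D through the new C13–C16 bond), the C12 σ-alkylpalladium is intercepted by transmetalation with B2pin2 and C–B reductive elimination, and perborate converts C–B into C–O with retention. The closest known reaction type is the Pd(OAc)2/B2pin2/MeOH borylative cyclization of 1,6-enynes to homoallylic alkylboronates (with the related hydridopalladium reductive and Alder-ene enyne cyclizations), shown for acyclic olefin partners and extended here to an endocyclic 1,2-disubstituted olefin that gives a bridged secondary alkylboronate. C13 is set by the tether: C15 hangs from the β face of C8, so C16 can reach only the β face of C13, the only way a cis-bridged bicyclo[3.2.1]octane can form. C12 is set by the syn stereospecificity of migratory insertion, which places palladium, and after two retentive steps boron and then oxygen, on the same β face as C16; this cis relation cannot come from anti additions to the olefin or from epoxide opening. The step needs 5-exo over 6-endo insertion (normal for a three-atom tether) and borylation faster than β-hydride loss; the latter should be helped by the rigid chair of the new bicycle, in which the equatorial C12–Pd bond has no syn-coplanar hydrogen (H-13 is trans and at a bridgehead, the C11 hydrogens are gauche), and by phosphine-free conditions.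

**Step 13**
Reactants: 15 GA50 methyl ester 2β,3β-acetonide
Product: 16 GA50 2β,3β-acetonide (free C7 acid)
Conditions: n-PrSLi, HMPA, rt; then 0.5 M HCl to pH 4, 0 °C
Reagents that add atoms: none
Why: SN2 demethylation by thiolate at the ester methyl carbon is independent of the steric shielding of the C7 carbonyl and spares the lactone (tertiary C10–O); the acetonide keeps O3 masked so that no retro-aldol epimerisation at C3 can occur.

**Step 14**
Reactants: 16 GA50 2β,3β-acetonide
Product: 17 GA50
Conditions: AcOH/H2O 4:1, 45 °C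
Reagents that add atoms: none
Why: Mild acid hydrolysis of the isopropylidene acetal frees the 2β,3β-diol; a 16-ene without a 13-hydroxyl should tolerate aqueous acetic acid without Wagner–Meerwein rearrangement.

**Compound list**
1 | gibberellic acid (GA3) | C=C1C[C@]23C[C@@]1(O)CC[C@H]2[C@@]12C=C[C@H](O)[C@@](C)(C(=O)O1)[C@H]2[C@@H]3C(=O)O | starting material
2 | GA3 methyl ester | C=C1C[C@]23C[C@@]1(O)CC[C@H]2[C@@]12C=C[C@H](O)[C@@](C)(C(=O)O1)[C@H]2[C@@H]3C(=O)OC | intermediate
3 | 17-nor-16-oxo-GA3 methyl ester (3β,13-dihydroxy-Δ1, 16-ketone) | O=C1C[C@]23C[C@@]1(O)CC[C@H]2[C@@]12C=C[C@H](O)[C@@](C)(C(=O)O1)[C@H]2[C@@H]3C(=O)OC | intermediate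
4 | 1β-chloro-17-nor-16-oxo-GA5 methyl ester (1β-chloro-Δ2, 13-hydroxy-16-ketone) | O=C1C[C@]23C[C@@]1(O)CC[C@H]2[C@@]12[C@H](Cl)C=C[C@@](C)(C(=O)O1)[C@H]2[C@@H]3C(=O)OC | intermediate
5 | 17-nor-16-oxo-GA5 methyl ester (Δ2, 13-hydroxy-16-ketone) | O=C1C[C@]23C[C@@]1(O)CC[C@H]2[C@@]12CC=C[C@@](C)(C(=O)O1)[C@H]2[C@@H]3C(=O)OC | intermediate
6 | 17-nor-16-oxo-GA8 methyl ester (2β,3β,13-triol, 16-ketone) | O=C1C[C@]23C[C@@]1(O)CC[C@H]2[C@@]12C[C@H](O)[C@H](O)[C@@](C)(C(=O)O1)[C@H]2[C@@H]3C(=O)OC | intermediate
7 | 2β,3β-O-isopropylidene derivative of 6 | O=C1C[C@]23C[C@@]1(O)CC[C@H]2[C@@]12C[C@@H]4OC(C)(C)O[C@@H]4[C@@](C)(C(=O)O1)[C@H]2[C@@H]3C(=O)OC | intermediate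
8 | 13,16-seco keto acid (13-oxo; C8β–CH2–CO2H; 2β,3β-acetonide; C7 methyl ester) | OC(=O)C[C@]23CC(=O)CC[C@H]2[C@@]12C[C@@H]4OC(C)(C)O[C@@H]4[C@@](C)(C(=O)O1)[C@H]2[C@@H]3C(=O)OC | intermediate
9 | N-acyloxyphthalimide ester of 8 | O=C(ON5C(=O)c6ccccc6C5=O)C[C@]23CC(=O)CC[C@H]2[C@@]12C[C@@H]4OC(C)(C)O[C@@H]4[C@@](C)(C(=O)O1)[C@H]2[C@@H]3C(=O)OC | intermediate
10 | silyl-alkynyl 13-ketone (C8β–CH2–C≡C–SiMe3) | C[Si](C)(C)C#CC[C@]23CC(=O)CC[C@H]2[C@@]12C[C@@H]4OC(C)(C)O[C@@H]4[C@@](C)(C(=O)O1)[C@H]2[C@@H]3C(=O)OC | intermediate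
11 | Δ12-en-13-yl triflate | C[Si](C)(C)C#CC[C@]23CC(OS(=O)(=O)C(F)(F)F)=CC[C@H]2[C@@]12C[C@@H]4OC(C)(C)O[C@@H]4[C@@](C)(C(=O)O1)[C@H]2[C@@H]3C(=O)OC | intermediate
12 | Δ12-olefin with silyl-protected propargyl group | C[Si](C)(C)C#CC[C@]23CC=CC[C@H]2[C@@]12C[C@@H]4OC(C)(C)O[C@@H]4[C@@](C)(C(=O)O1)[C@H]2[C@@H]3C(=O)OC | intermediate
13 | 1,6-enyne (Δ12-olefin, C8β-propargyl) | C#CC[C@]23CC=CC[C@H]2[C@@]12C[C@@H]4OC(C)(C)O[C@@H]4[C@@](C)(C(=O)O1)[C@H]2[C@@H]3C(=O)OC | intermediate
14 | 12β-(pinacolboryl)-16-ene tetracycle (2β,3β-acetonide, C7 methyl ester) | C=C1C[C@]23C[C@H]1[C@H](B5OC(C)(C)C(C)(C)O5)C[C@H]2[C@@]12C[C@@H]4OC(C)(C)O[C@@H]4[C@@](C)(C(=O)O1)[C@H]2[C@@H]3C(=O)OC | intermediate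
15 | GA50 methyl ester 2β,3β-acetonide | C=C1C[C@]23C[C@H]1[C@H](O)C[C@H]2[C@@]12C[C@@H]4OC(C)(C)O[C@@H]4[C@@](C)(C(=O)O1)[C@H]2[C@@H]3C(=O)OC | intermediate
16 | GA50 2β,3β-acetonide | C=C1C[C@]23C[C@H]1[C@H](O)C[C@H]2[C@@]12C[C@@H]4OC(C)(C)O[C@@H]4[C@@](C)(C(=O)O1)[C@H]2[C@@H]3C(=O)O | intermediate
17 | GA50 | C=C1C[C@]23C[C@H]1[C@H](O)C[C@H]2[C@@]12C[C@H](O)[C@H](O)[C@@](C)(C(=O)O1)[C@H]2[C@@H]3C(=O)O | target

**Total step count:** 14
**Longest linear sequence:** 14 steps (1 → 17)

**Steps most likely to fail**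

1. Step 12 (proposed new method). The C12 alkylpalladium may lose a β-hydride (Alder-ene diene) or be protonated before boron transfer, the hydridopalladium may isomerise the ring olefin, or insertion into the ring olefin may be so slow that the alkyne oligomerises. The fallback uses known radical chemistry and puts the C12 oxygen in before ring D is closed; it sets out from 10 and returns at 15. Desilylation of 10 (K2CO3, MeOH) gives the terminal alkynyl 13-ketone F1. The kinetic C12 enolate (KN(SiMe3)2, −78 °C) is hydroxylated with 2-(phenylsulfonyl)-3-phenyloxaziridine from the β face (ring B shields the α face) to the 12β-hydroxy-13-ketone F2. Et3SiOTf/2,6-lutidine gives the 12β-triethylsilyl ether F3. Luche reduction (NaBH4, CeCl3·7H2O, MeOH, −40 °C) gives the 13-alcohol F4 (drawn 13β; either epimer serves). PhOC(S)Cl/pyridine/DMAP gives the 13-O-phenyl thionocarbonate F5. Bu3SnH/AIBN added slowly in dilute refluxing toluene generates the C13 radical (Barton–McCombie fragmentation), which closes ring D by 5-exo-dig addition to the alkyne to give the 12β-silyloxy tetracycle F6. AcOH/THF/H2O (3:1:1, rt) removes the silyl group and gives 15.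

2. Step 8. The neopentyl-type C15 radical may be reduced or dimerise before nickel captures it, the keto acid may sit as its cyclic pseudo-acid and resist activation, or the zinc acetylide may add to the C13 ketone. The fallback keeps C16 and adds C17 by classical homologation; it sets out from 7 and returns at 13. Pb(OAc)4 in MeOH/PhH cleaves the ketol to the 13-keto C16 methyl ester F7. KN(SiMe3)2/PhNTf2 gives the Δ12-enol triflate ester F8. Pd(OAc)2/PPh3/HCO2H/n-Bu3N gives the Δ12-olefin ester F9. i-Bu2AlH (1 equiv, PhMe, −78 °C) reduces only the unhindered C16 ester to the aldehyde F10. Seyferth–Gilbert homologation in its Ohira–Bestmann form (dimethyl (1-diazo-2-oxopropyl)phosphonate, K2CO3, MeOH) gives 13.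

3. Step 5. Facial selectivity of osmylation may be poor, giving the 2α,3α-diol alongside or instead of the 2β,3β-diol. The fallback delivers the cis-diol to the face opposite to that chosen by an electrophile; it sets out from 5 and returns at 6. Woodward cis-hydroxylation (I2, AgOAc, moist AcOH: iodonium on the face the electrophile prefers, trans acetate opening, acetoxonium closure with inversion, hydrolysis) gives the 2β,3β-cis-hydroxy acetate F11 (drawn as the 3-acetate; acyl migration makes the position immaterial). Brief methanolysis (K2CO3, MeOH, 0 °C) gives 6.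

**Further compounds**
F1 | step 12 | terminal alkynyl 13-ketone (C8β-propargyl) | C#CC[C@]23CC(=O)CC[C@H]2[C@@]12C[C@@H]4OC(C)(C)O[C@@H]4[C@@](C)(C(=O)O1)[C@H]2[C@@H]3C(=O)OC
F2 | step 12 | 12β-hydroxy-13-ketone | C#CC[C@]23CC(=O)[C@H](O)C[C@H]2[C@@]12C[C@@H]4OC(C)(C)O[C@@H]4[C@@](C)(C(=O)O1)[C@H]2[C@@H]3C(=O)OC
F3 | step 12 | 12β-triethylsilyl ether of F2 | C#CC[C@]23CC(=O)[C@H](O[Si](CC)(CC)CC)C[C@H]2[C@@]12C[C@@H]4OC(C)(C)O[C@@H]4[C@@](C)(C(=O)O1)[C@H]2[C@@H]3C(=O)OC
F4 | step 12 | 13-alcohol (drawn 13β) with 12β-triethylsilyloxy group | C#CC[C@]23C[C@H](O)[C@H](O[Si](CC)(CC)CC)C[C@H]2[C@@]12C[C@@H]4OC(C)(C)O[C@@H]4[C@@](C)(C(=O)O1)[C@H]2[C@@H]3C(=O)OC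
F5 | step 12 | 13-O-phenyl thionocarbonate of F4 | C#CC[C@]23C[C@H](OC(=S)Oc5ccccc5)[C@H](O[Si](CC)(CC)CC)C[C@H]2[C@@]12C[C@@H]4OC(C)(C)O[C@@H]4[C@@](C)(C(=O)O1)[C@H]2[C@@H]3C(=O)OC
F6 | step 12 | 12β-triethylsilyl ether of 15 | C=C1C[C@]23C[C@H]1[C@H](O[Si](CC)(CC)CC)C[C@H]2[C@@]12C[C@@H]4OC(C)(C)O[C@@H]4[C@@](C)(C(=O)O1)[C@H]2[C@@H]3C(=O)OC
F7 | step 8 | 13-keto C16 methyl ester (13,16-seco diester) | COC(=O)C[C@]23CC(=O)CC[C@H]2[C@@]12C[C@@H]4OC(C)(C)O[C@@H]4[C@@](C)(C(=O)O1)[C@H]2[C@@H]3C(=O)OC
F8 | step 8 | Δ12-en-13-yl triflate C16 methyl ester | COC(=O)C[C@]23CC(OS(=O)(=O)C(F)(F)F)=CC[C@H]2[C@@]12C[C@@H]4OC(C)(C)O[C@@H]4[C@@](C)(C(=O)O1)[C@H]2[C@@H]3C(=O)OC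
F9 | step 8 | Δ12-olefin C16 methyl ester | COC(=O)C[C@]23CC=CC[C@H]2[C@@]12C[C@@H]4OC(C)(C)O[C@@H]4[C@@](C)(C(=O)O1)[C@H]2[C@@H]3C(=O)OC
F10 | step 8 | Δ12-olefin C16 aldehyde | O=CC[C@]23CC=CC[C@H]2[C@@]12C[C@@H]4OC(C)(C)O[C@@H]4[C@@](C)(C(=O)O1)[C@H]2[C@@H]3C(=O)OC
F11 | step 5 | 2β-hydroxy-3β-acetoxy-17-nor-16-oxo derivative (monoacetate of 6) | O=C1C[C@]23C[C@@]1(O)CC[C@H]2[C@@]12C[C@H](O)[C@H](OC(C)=O)[C@@](C)(C(=O)O1)[C@H]2[C@@H]3C(=O)OC
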